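**Strategy.** The benzene ring (ring A) is built last from two open-chain partners. Numbered from the bridge-bearing carbon C1, ring A has oxygen on C2, C4 and C6 and the acyl group on C3 between two of them; a 1,1,3-trioxygenated diene and an ynone with an alkoxy group on its β-carbon deliver exactly this alternation. One cycloaddition–aromatisation forms C1–C2 and C3–C4, closes ring A and sets its whole substitution pattern with the C6 methyl ether already distinguished from the two phenols. The precursor is a silyl ketene acetal diene whose terminus carries the intact pyrone (ring B) through the future bridge CH2, its 4-oxygen silylated; the ynone carries the (R)-sec-butyl ketone.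

Key step: step 10

Remark: lithium and silicon on the ambident pyranone oxygen are drawn at O4 (attachment at the ring carbonyl oxygen would give the same products after work-up), and (R)-2-methylbutanoic acid is taken as a commercial single enantiomer.

**Route**

Step 1
Reactants: 1 pentan-3-one
Product: 2 (Z)-3-(trimethylsilyloxy)pent-2-ene (E/Z mixture acceptable)
Conditions: Me3SiCl, Et3N, DMF, 90 °C
Reagents that add atoms: chlorotrimethylsilane, C[Si](C)(C)Cl
Why: Amine-mediated O-silylation of a symmetrical ketone (silyl enol ether formation) has no regiochemical issue, and the enol ether geometry is irrelevant because this double bond becomes C5=C6 of the pyranone.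

Step 2
Reactants: 2 (Z)-3-(trimethylsilyloxy)pent-2-ene; 3 malonyl dichloride
Product: 5 6-ethyl-4-hydroxy-5-methyl-2H-pyran-2-one, via 4-methyl-3,5-dioxoheptanoyl chloride 4 (not isolated)
Conditions: Et2O, −78 °C → rt
Reagents that add atoms: none
Why: Acylation–lactonisation of a silyl enol ether with malonyl dichloride: C-acylation with loss of Me3SiCl gives 4, whose enol oxygen closes onto the second acid chloride (6-exo-trig) and the ring tautomerises to the 4-hydroxy-2-pyranone.

Step 3
Reactants: 6 methyl acetate; 7 acrolein
Product: 9 methyl 3-hydroxypent-4-enoate (racemic), via lithium enolate of methyl acetate 8 (not isolated)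
Conditions: LiN(i-Pr)2, THF, −78 °C; then 7, −78 °C; aq. NH4Cl
Reagents that add atoms: none
Why: Aldol addition of a lithium ester enolate to the aldehyde carbonyl of acrolein (1,2-addition at low temperature); the carbinol centre is racemic and is erased in step 4.

Step 4
Reactants: 9 methyl 3-hydroxypent-4-enoate
Product: 10 methyl 3-oxopent-4-enoate (Nazarov reagent)
Conditions: CrO3, H2SO4, H2O, acetone, 0 °C
Reagents that add atoms: none
Why: Jones oxidation of a secondary allylic alcohol to the vinyl ketone under acidic conditions, which avoid base-induced polymerisation of the product; it is used at once.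

Step 5
Reactants: 5 6-ethyl-4-hydroxy-5-methyl-2H-pyran-2-one; 10 methyl 3-oxopent-4-enoate
Product: 11 methyl 5-(6-ethyl-4-hydroxy-5-methyl-2-oxo-2H-pyran-3-yl)-3-oxopentanoate
Conditions: Et3N (0.1 equiv), CH2Cl2, 0 °C → rt
Reagents that add atoms: none
Why: Michael addition of the 4-hydroxy-2-pyranone through C3, its only ring CH, to the vinyl ketone; the pyranone (pKa about 5) is the only species the catalytic amine deprotonates, so the β-keto ester should not add to a second acceptor.

Step 6
Reactants: 11 methyl 5-(6-ethyl-4-hydroxy-5-methyl-2-oxo-2H-pyran-3-yl)-3-oxopentanoate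
Product: 13 methyl (E)-5-(6-ethyl-4-hydroxy-5-methyl-2-oxo-2H-pyran-3-yl)-3-methoxypent-2-enoate, via cyclic methyl ketal 12 (not isolated)
Conditions: HC(OMe)3, MeOH, H2SO4 (cat.), rt; then NaOMe (3 equiv), MeOH, 0 °C → rt; cold 0.5 M HCl to pH 3
Reagents that add atoms: trimethyl orthoformate, COC(OC)OC (the methoxy group it delivers can exchange with methanol, CO, and NaOMe, [Na+].[O-]C)
Why: Acid-catalysed mixed ketalisation with the pyranone hydroxyl as internal partner (as for 4-hydroxycoumarin–ketone adducts in acidic methanol) masks that hydroxyl and installs the methoxy group, and methoxide then induces E1cB elimination (retro-oxa-Michael, as known for ketals of β-keto esters) in which the far better leaving group, the pyronate, departs while reversible methoxide addition equilibrates the enol ether to the (E) isomer.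

Step 7
Reactants: 13 methyl (E)-5-(6-ethyl-4-hydroxy-5-methyl-2-oxo-2H-pyran-3-yl)-3-methoxypent-2-enoate
Product: 15 6-ethyl-5-methyl-3-[(2Z,4Z)-3,5-dimethoxy-5-(trimethylsilyloxy)penta-2,4-dien-1-yl]-4-(trimethylsilyloxy)-2H-pyran-2-one, via dilithium pyronate dienolate 14 (not isolated)
Conditions: LiN(i-Pr)2 (2.2 equiv), THF, −78 °C; then Me3SiCl (3 equiv), −78 → 0 °C; pentane, filtration under Ar
Reagents that add atoms: chlorotrimethylsilane, C[Si](C)(C)Cl
Why: γ-Deprotonation and O-silylation of a β-methoxy enoate (Brassard-type diene synthesis), in which the first equivalent of base converts the pyranone into its 4-oxide and thereby shuts down the vinylogous acidity of the 6-ethyl group, so that the second equivalent removes the γ-hydrogen cis to the ester and Me3SiCl caps both oxygens, the pyronylmethyl group taking the outside position to avoid allylic strain.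

Step 8
Reactants: 16 (R)-2-methylbutanoic acid
Product: 18 (R)-N-methoxy-N,2-dimethylbutanamide, via acyl imidazole 17 (not isolated)
Conditions: 1,1'-carbonyldiimidazole, CH2Cl2, 0 °C → rt; then MeNH(OMe)·HCl, rt
Reagents that add atoms: N,O-dimethylhydroxylamine hydrochloride, CNOC.Cl
Why: Weinreb amide formation through the acyl imidazole, an activation that uses neither an acid chloride nor a tertiary amine and so avoids ketene formation and keeps the α-stereocentre.

Step 9
Reactants: 19 ethoxyacetylene; 18 (R)-N-methoxy-N,2-dimethylbutanamide
Product: 22 (4R)-1-ethoxy-4-methylhex-1-yn-3-one, via lithium ethoxyacetylide 20 (not isolated), via tetrahedral lithium adduct 21 (not isolated)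
Conditions: n-BuLi, THF, −78 °C; then 18, −78 → −30 °C; cold aq. NH4Cl; Et3N-deactivated silica
Reagents that add atoms: none
Why: Acylation of a lithium acetylide by a Weinreb amide, in which the chelated adduct 21 persists until the quench and prevents double addition, while the weakly basic acetylide does not enolise the amide, so the (R) centre should be retained; the acid-sensitive ynone is worked up near neutrality.

Step 10
Reactants: 15 6-ethyl-5-methyl-3-[(2Z,4Z)-3,5-dimethoxy-5-(trimethylsilyloxy)penta-2,4-dien-1-yl]-4-(trimethylsilyloxy)-2H-pyran-2-one; 22 (4R)-1-ethoxy-4-methylhex-1-yn-3-one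
Product: 25 3-{[2-ethoxy-4-hydroxy-6-methoxy-3-((2R)-2-methylbutanoyl)phenyl]methyl}-6-ethyl-4-hydroxy-5-methyl-2H-pyran-2-one, via cyclohexa-1,4-diene cycloadduct 23 (not isolated), via bis-silyl ether 24 (not isolated)
Conditions: toluene (1 M), 60 °C, Ar; then 0.5 M HCl, THF, 0 °C
Reagents that add atoms: none
Why: Proposed new method: the diene is a doubly donor-activated vinylogous silyl ketene acetal with its largest HOMO coefficient on the pyronylmethyl-bearing terminus, and the ynone is polarised in one direction by both its carbonyl and its ethoxy group so that the ethoxy-bearing carbon is the electrophilic one; the two should combine in a strongly asynchronous (4+2) cycloaddition, or in the stepwise limit by Mukaiyama–Michael addition and 6-exo-trig closure of the allenolate carbon onto the silyl oxocarbenium carbon, to give 23. The closest known reaction type is the Diels–Alder–aromatisation of Brassard-, Chan- and Danishefsky-type dienes with acetylenic esters and ketones to give resorcinol derivatives; an ynone with an alkoxy group on its β-carbon has not been shown in this role. Ring A closes as a six-membered carbocycle by intermolecular (4+2) union forming C1–C2 and C3–C4, and 1,4-elimination of methanol across the two sp3 carbons aromatises it to 24, whose two O–Si bonds are hydrolysed on work-up. No stereocentre is created in the product because both transient sp3 ring carbons become sp2, and the existing (R) centre beside the carbonyl meets neither base nor Lewis acid. The step needs regioselectivity, secured by the matched polarisation that places the acyl carbon between the ethoxy carbon and the new hydroxyl carbon, and chemoselectivity, secured because C3 of the silylated pyranone is fully substituted and the pyranone diene is far less electron-rich than the ketene acetal.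

Step 11
Reactants: 25 3-{[2-ethoxy-4-hydroxy-6-methoxy-3-((2R)-2-methylbutanoyl)phenyl]methyl}-6-ethyl-4-hydroxy-5-methyl-2H-pyran-2-one
Product: 26 3-{[2,4-dihydroxy-6-methoxy-3-((2R)-2-methylbutanoyl)phenyl]methyl}-6-ethyl-4-hydroxy-5-methyl-2H-pyran-2-one (target)
Conditions: BCl3 (5 equiv), CH2Cl2, −78 °C → rt; then ice-water
Reagents that add atoms: none
Why: Chelation-directed ether cleavage by BCl3, in which boron bridges the ketone oxygen and the ortho ethoxy oxygen and chloride removes the ethyl group, while the C6 methyl ether has no carbonyl neighbour and is not activated (the selective ortho dealkylation of 2-alkoxyaryl ketones); the low temperature and absence of base should protect the α-stereocentre.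

**Compound list**

1 | pentan-3-one | CCC(=O)CC | starting material
2 | (Z)-3-(trimethylsilyloxy)pent-2-ene (major isomer) | CC/C(O[Si](C)(C)C)=C/C | intermediate
3 | malonyl dichloride | O=C(Cl)CC(=O)Cl | starting material
4 | 4-methyl-3,5-dioxoheptanoyl chloride (racemic, not isolated) | CCC(=O)C(C)C(=O)CC(=O)Cl | intermediate
5 | 6-ethyl-4-hydroxy-5-methyl-2H-pyran-2-one | CCc1oc(=O)cc(O)c1C | intermediate
6 | methyl acetate | COC(C)=O | starting material
7 | acrolein | C=CC=O | starting material
8 | lithium enolate of methyl acetate (not isolated) | [Li+].COC([O-])=C | intermediate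
9 | methyl 3-hydroxypent-4-enoate (racemic) | COC(=O)CC(O)C=C | intermediate
10 | methyl 3-oxopent-4-enoate (Nazarov reagent) | COC(=O)CC(=O)C=C | intermediate
11 | methyl 5-(6-ethyl-4-hydroxy-5-methyl-2-oxo-2H-pyran-3-yl)-3-oxopentanoate (in equilibrium with its bicyclic hemiketal) | CCc1oc(=O)c(CCC(=O)CC(=O)OC)c(O)c1C | intermediate
12 | methyl 2-(7-ethyl-2-methoxy-8-methyl-5-oxo-3,4-dihydro-2H,5H-pyrano[4,3-b]pyran-2-yl)acetate (racemic, not isolated) | CCc1oc(=O)c2c(c1C)OC(OC)(CC(=O)OC)CC2 | intermediate
13 | methyl (E)-5-(6-ethyl-4-hydroxy-5-methyl-2-oxo-2H-pyran-3-yl)-3-methoxypent-2-enoate | CCc1oc(=O)c(CC/C(OC)=C\C(=O)OC)c(O)c1C | intermediate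
14 | dilithium salt of 13, pyronate and ester dienolate (not isolated) | [Li+].[Li+].CO/C([O-])=C/C(OC)=C/Cc1c([O-])c(C)c(CC)oc1=O | intermediate
15 | 6-ethyl-5-methyl-3-[(2Z,4Z)-3,5-dimethoxy-5-(trimethylsilyloxy)penta-2,4-dien-1-yl]-4-(trimethylsilyloxy)-2H-pyran-2-one (ketene acetal geometry of no consequence) | CO/C(O[Si](C)(C)C)=C/C(OC)=C/Cc1c(O[Si](C)(C)C)c(C)c(CC)oc1=O | intermediate
16 | (R)-2-methylbutanoic acid | OC(=O)[C@H](C)CC | starting material
17 | (R)-1-(1H-imidazol-1-yl)-2-methylbutan-1-one (not isolated) | O=C([C@H](C)CC)n1ccnc1 | intermediate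
18 | (R)-N-methoxy-N,2-dimethylbutanamide | CON(C)C(=O)[C@H](C)CC | intermediate
19 | ethoxyacetylene | CCOC#C | starting material
20 | lithium ethoxyacetylide (not isolated) | [Li+].CCOC#[C-] | intermediate
21 | lithium (4R)-1-ethoxy-3-[methoxy(methyl)amino]-4-methylhex-1-yn-3-olate (mixture at C3, not isolated) | [Li+].CCOC#CC([O-])([C@H](C)CC)N(C)OC | intermediate
22 | (4R)-1-ethoxy-4-methylhex-1-yn-3-one | CCOC#CC(=O)[C@H](C)CC | intermediate
23 | cyclohexa-1,4-diene cycloadduct of 15 and 22 (mixture at the two sp3 ring carbons, not isolated) | CCOC1=C(C(=O)[C@H](C)CC)C(OC)(O[Si](C)(C)C)C=C(OC)C1Cc1c(O[Si](C)(C)C)c(C)c(CC)oc1=O | intermediate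
24 | bis(trimethylsilyl) ether of 25 (not isolated) | CCOc1c(C(=O)[C@H](C)CC)c(O[Si](C)(C)C)cc(OC)c1Cc1c(O[Si](C)(C)C)c(C)c(CC)oc1=O | intermediate
25 | 3-{[2-ethoxy-4-hydroxy-6-methoxy-3-((2R)-2-methylbutanoyl)phenyl]methyl}-6-ethyl-4-hydroxy-5-methyl-2H-pyran-2-one | CCOc1c(C(=O)[C@H](C)CC)c(O)cc(OC)c1Cc1c(O)c(C)c(CC)oc1=O | intermediate
26 | 3-{[2,4-dihydroxy-6-methoxy-3-((2R)-2-methylbutanoyl)phenyl]methyl}-6-ethyl-4-hydroxy-5-methyl-2H-pyran-2-one | CCc1oc(=O)c(Cc2c(OC)cc(O)c(C(=O)[C@H](C)CC)c2O)c(O)c1C | target

**Totals.** Total step count: 11. Longest linear sequence: 7 steps (1, 2, 5, 6, 7, 10, 11; the branch through steps 3 and 4 is equally long).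

**Steps most likely to fail**

Step 10 (key step). The cycloaddition may be too slow at temperatures the ynol ether tolerates, so that retro-ene loss of ethylene from 22 or addition of the diene to the ketone carbonyl takes over. If the silyloxy group left in the aromatisation instead of methanol, the resulting ortho methyl ether would still be cleaved in step 11. The fallback uses known chemistry, sets out from 16 and 5 and comes back at 26. Acid 16 is converted with oxalyl chloride and catalytic DMF into (R)-2-methylbutanoyl chloride F1. F1 acylates commercial phloroglucinol (AlCl3, nitrobenzene–CH2Cl2, Friedel–Crafts acylation) to (R)-1-(2,4,6-trihydroxyphenyl)-2-methylbutan-1-one F2. The 4-hydroxyl, the only one not hydrogen-bonded to the ketone, is methylated with one equivalent of Me2SO4 and K2CO3 in acetone to (R)-1-(2,6-dihydroxy-4-methoxyphenyl)-2-methylbutan-1-one F3. Pyranone 5 and Eschenmoser's salt give the Mannich base 3-[(dimethylamino)methyl]-6-ethyl-4-hydroxy-5-methyl-2H-pyran-2-one F4. Warmed with excess F3 in dioxane, F4 should lose dimethylamine to the 3-methylenepyran-2,4-dione, which one of the two equivalent free ring carbons of F3 captures to give 26.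

Step 7. Proton transfer from the 6-ethyl group of the pyronate to the dienolate, silylation at carbon instead of oxygen, or hydrolysis of the labile bis-silyl diene during salt removal would erode 15. The fallback sets out from 22 and 5 and comes back at 26; it joins the pyrone only after ring A exists. Commercial methyl (E)-3-methoxybut-2-enoate is converted with LiN(i-Pr)2 and Me3SiCl into (Z)-1,3-dimethoxy-1-(trimethylsilyloxy)buta-1,3-diene F5, which has no competing acidic site. F5 is combined with 22 under the conditions of step 10 to give (R)-1-(2-ethoxy-6-hydroxy-4-methoxyphenyl)-2-methylbutan-1-one F6. BCl3 removes the chelated ethyl group of F6 to give F3, and F3 is bridged to 5 through the Mannich base F4 as described for step 10.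

Step 6. Ketalisation may stall or divert to dehydration products, and the hydroxy enoate may close again to the ketal during acidification. The fallback sets out from 11 and comes back at 13 through a conventional protecting group. Mitsunobu O-benzylation of the acidic pyranone hydroxyl (BnOH, PPh3, diisopropyl azodicarboxylate, THF) should give methyl 5-[4-(benzyloxy)-6-ethyl-5-methyl-2-oxo-2H-pyran-3-yl]-3-oxopentanoate F7. Trimethyl orthoformate with catalytic TsOH in methanol converts the β-keto ester into methyl (E)-5-[4-(benzyloxy)-6-ethyl-5-methyl-2-oxo-2H-pyran-3-yl]-3-methoxypent-2-enoate F8. Hydrogenolysis (H2, Pd/C, EtOAc) then releases 13 under neutral conditions without aqueous acid.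

**Further compounds**

F1 | step 10 | (R)-2-methylbutanoyl chloride | ClC(=O)[C@H](C)CC
F2 | step 10 | (R)-1-(2,4,6-trihydroxyphenyl)-2-methylbutan-1-one | O=C([C@H](C)CC)c1c(O)cc(O)cc1O
F3 | step 10 | (R)-1-(2,6-dihydroxy-4-methoxyphenyl)-2-methylbutan-1-one | O=C([C@H](C)CC)c1c(O)cc(OC)cc1O
F4 | step 10 | 3-[(dimethylamino)methyl]-6-ethyl-4-hydroxy-5-methyl-2H-pyran-2-one | CCc1oc(=O)c(CN(C)C)c(O)c1C
F5 | step 7 | (Z)-1,3-dimethoxy-1-(trimethylsilyloxy)buta-1,3-diene | CO/C(O[Si](C)(C)C)=C/C(OC)=C
F6 | step 7 | (R)-1-(2-ethoxy-6-hydroxy-4-methoxyphenyl)-2-methylbutan-1-one | CCOc1cc(OC)cc(O)c1C(=O)[C@H](C)CC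
F7 | step 6 | methyl 5-[4-(benzyloxy)-6-ethyl-5-methyl-2-oxo-2H-pyran-3-yl]-3-oxopentanoate | CCc1oc(=O)c(CCC(=O)CC(=O)OC)c(OCc2ccccc2)c1C
F8 | step 6 | methyl (E)-5-[4-(benzyloxy)-6-ethyl-5-methyl-2-oxo-2H-pyran-3-yl]-3-methoxypent-2-enoate | CCc1oc(=O)c(CC/C(OC)=C\C(=O)OC)c(OCc2ccccc2)c1C
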